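The numbers in the tables stem from a simulated flask for an exercise; noise was put on by code.

The ratio of target at 38 min to target at 7.6 min is 2.24 in the north-west run, and I call this the reach, ρ: how many times its first reading a flask has made by the last reading, counting only target formed in the flask.

| flask | substrate | partner | target | time |
|---|---|---|---|---|
| north-west | 80.0 mM | 64.0 mM |  |  |
| north-east | 40.0 mM | 24.0 mM |  |  |
| south-east | 80.0 mM | 96.0 mM |  |  |
| south-west | 80.0 mM | 64.0 mM | 40.0 mM |  |
| north | 26.0 mM | 64.0 mM |  | 38 min |

- north-west run (time / min: [target] / mM): 7.6: 15.2; 15: 24.9; 23: 29.7; 30: 32.6; 38: 34.0
- north-east run (time / min: [target] / mM): 7.6: 6.8; 15: 10.7; 23: 12.8; 30: 14.4; 38: 15.5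
- south-east run (time / min: [target] / mM): 7.6: 18.0; 15: 28.5; 23: 33.8; 30: 36.6; 38: 38.6
- south-west run (time / min: [target] / mM): 7.6: 55.7; 15: 64.7; 23: 69.5; 30: 71.8; 38: 74.6

(scatter of a reading: 0.4 mM)

- Overall: substrate + partner -> target.
- Constant volume, constant temperature.
- Readings of a species count what is bound in complexes too.
- "The second partner" is partner.
- An order is taken over about fifteen percent of the charge, up and down.

- the power of [partner] that the first rate follows, about the charge of the north-west run; measure it at two percent of substrate made into target
- the power of [substrate] that the first rate follows, about the charge of the north-west run; measure it at two percent of substrate made into target (one fixed amount of target, the same in the runs compared)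
- target in the north run at 38 min, as a share of the substrate charged

The north-east run gives ρ = 2.28, the south-east run 2.14, and the south-west run, once its added target is subtracted, 2.20. A first reading of 6.8 mM with a scatter of 0.4 mM is good to about 5.88%, and the partner charges differ by a factor of 4.00, so I read these ratios as one number. So I assume the same reach for the north run, whose target at 38 min then follows from its first reading, and I estimate that reading from the charges.

If a rate follows a charge raised to a power n, called the order, then n is the logarithm of the rate ratio over the logarithm of the charge ratio. Going from the north-west to the south-east run changes partner alone, so the first readings give an order in partner of 0.417. The north-east run changes both charges, and after taking out the partner's part I get an order in substrate of 0.570. Both are averages over the first 7.6 min, not rates at the asked two percent.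

The north run has the partner charge of the north-west run, so I scale for substrate alone and expect a first reading of 8.01 mM. Multiplying by ρ gives 17.9 mM, below the 26.0 mM allowed by substrate, the limiting reagent in the north run. My reckoning is therefore 68.8% of the substrate charged.

The forecast says “It looks like a catalyst dying with time” and gives orders of 0.48 in partner and 0.4 in substrate with 64% for the north run, a share lower than mine.

The flask gives orders of 0.34 in partner and 0.42 in substrate, and 60.0% for the north run.

    substrate ⇌ intermediate + by-product (0.4638 min⁻¹, 17.88 M⁻¹ min⁻¹)
    intermediate + partner → target (6.780 M⁻¹ min⁻¹)
    substrate + partner ⇌ idle substrate-reagent adduct, settled at all times (51.70 M⁻¹)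
    2 partner → lost reagent (3.150 M⁻¹ min⁻¹)

The north run holds 15.6 mM at 38 min, so on my estimated first reading its reach is 1.95, and it stands at 60.0% mainly because two partner combine into lost reagent. With that path taken away the same run gives 89.0%. In the south-east run, the north-west ρ applied to the first reading promises 40.3 mM, against 38.6 mM read at 38 min, and that run comes to 40.0 mM at 44.3 min.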